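**Plan**
- Retrosynthesis: remove the two acyl groups (acetyl on O4, angeloyl on O3), cut both C–O bonds of the cis-3α,4α-diol back to a C3=C4 alkene, move the C8 carbonyl back to C9, then cut ring A at C1–C10 and C4–C5.
- Enabling feature: ring B (C5–C10), with the methyl on C10, the ring-fusion hydrogen on C5 and the isopropyl on C7, is a carvone ring once its carbonyl sits on C9 (C10 = enone α-carbon, C5 = β-carbon); C1–C4, with oxygen on C3 and methyl on C4, is a 2-silyloxy diene.
- Forward: ring B comes intact from (S)-carvone; ring A is closed across C5=C10 by a Diels–Alder reaction; the C9 carbonyl is moved to C8 (enol triflate, alkene, hydroboration, oxidation) while a C3 enol triflate stores the future C3=C4 alkene; the alkene is then released, cis-dihydroxylated and acylated twice.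
- Stereochemistry: C7 from carvone; C5 and C10 from diene addition anti to the C7 isopropyl (cis fusion from suprafacial addition); C3 and C4 from a Woodward cis-hydroxylation that places both oxygens on the α face; the Z alkene from angelic acid.

Key step: step 3

Assumption: eudesmane numbering is used (ring A = C1–C5 and C10, ring B = C5–C10, methyls on C4 and C10, isopropyl on C7) and β is the face of the C10 methyl; the C4 configuration drawn for 5–9 (4α-methyl, endo adduct) is immaterial because step 6 flattens C4, and the C8 carbinol configuration in 11–12 is immaterial because step 8 oxidises it.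

**Step 1**
Reactants: 1 (S)-(+)-carvone
Product: 2 (S)-carvotanacetone
Conditions: H2 (1 atm), RhCl(PPh3)3 (cat.), toluene, rt
Reagents that add atoms: none
Why: Homogeneous catalytic hydrogenation with RhCl(PPh3)3 should reduce the unhindered 1,1-disubstituted isopropenyl alkene much faster than the trisubstituted conjugated ring alkene, leaving the enone and the stereocentre (the later C7) untouched.

**Step 2**
Reactants: 3 pent-1-en-3-one
Product: 4 (Z)-3-(tert-butyldimethylsilyloxy)penta-1,3-diene
Conditions: TBSOTf, Et3N, Et2O, 0 °C to rt
Reagents that add atoms: tert-butyldimethylsilyl trifluoromethanesulfonate, CC(C)(C)[Si](C)(C)OS(=O)(=O)C(F)(F)F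
Why: Soft enolisation (O-silylation of the carbonyl by the silyl triflate, then deprotonation by the amine) should give the silyl dienol ether, with the Z isomer expected from an ethyl ketone so that the methyl lies cis to oxygen and on the outside of the s-cis diene.

**Step 3**
Reactants: 2 (S)-carvotanacetone; 4 (Z)-3-(tert-butyldimethylsilyloxy)penta-1,3-diene (excess)
Product: 5 3-(tert-butyldimethylsilyloxy)-4βH,5βH-eudesm-2-en-9-one (cis-fused; 4α-Me; 10β-Me; 7β-iPr)
Conditions: EtAlCl2 (0.3 equiv), toluene, −30 °C to rt; Et3N quench, aq. NaHCO3
Reagents that add atoms: none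
Why: EtAlCl2 binds the C9 carbonyl of 2 and the electron-rich diene adds in an asynchronous normal-demand [4+2] cycloaddition, the closest known reaction type being the Lewis-acid-promoted Diels–Alder reaction of carvone-type 2-methylcyclohex-2-enones with 2-silyloxy dienes. Ring A is closed as a six-membered carbocycle by the cycloaddition itself, both new σ-bonds (C4–C5 and C1–C10) forming suprafacially on the C5=C10 bond, so H5 and the C10 methyl must end up cis. The required regiochemistry comes from the silyloxy group on C3, which makes the neighbouring terminus C4 the nucleophilic end of the diene so that it bonds to the electrophilic β-carbon C5 while C1 closes on C10. The required facial selectivity comes from the C7 isopropyl group: the diene should add to the enone face anti to it, which sets C5 (β-H) and C10 (β-methyl) relative to C7. The C4 methyl is expected α from an endo transition state with the diene methyl outside, but this centre is planarised in step 6 and need not be controlled. Quenching with Et3N before aqueous work-up should preserve the acid-labile C2=C3 silyl enol ether, which protects the C3 carbonyl through steps 4 and 5.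

**Step 4**
Reactants: 5 3-(tert-butyldimethylsilyloxy)-4βH,5βH-eudesm-2-en-9-one
Product: 7 3-(tert-butyldimethylsilyloxy)-9-(trifluoromethanesulfonyloxy)-4βH,5βH-eudesma-2,8-diene, via potassium enolate 6 (not isolated)
Conditions: KN(SiMe3)2, THF, −78 °C; then PhNTf2, −78 to 0 °C
Reagents that add atoms: N-phenylbis(trifluoromethanesulfonimide), O=S(=O)(N(c1ccccc1)S(=O)(=O)C(F)(F)F)C(F)(F)F
Why: Enol triflate formation by O-sulfonylation of a kinetic enolate should be regiochemically unambiguous because C10 is quaternary and only C8 can be deprotonated, and the ring A silyl enol ether is inert to the amide base.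

**Step 5**
Reactants: 7 3-(tert-butyldimethylsilyloxy)-9-(trifluoromethanesulfonyloxy)-4βH,5βH-eudesma-2,8-diene
Product: 9 4βH,5βH-eudesm-8-en-3-one, via TBS enol ether 8 (not isolated)
Conditions: Pd(OAc)2 (cat.), PPh3, Bu3N, HCO2H, DMF, 60 °C; then 1 M HCl, THF, rt
Reagents that add atoms: none
Why: Palladium-catalysed formate reduction of the enol triflate (oxidative addition to zerovalent palladium formed in situ, formate exchange, decarboxylation, C–H reductive elimination) should give the C8=C9 alkene, after which dilute acid hydrolyses the silyl enol ether by protonation at C2 to unveil the C3 ketone.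

**Step 6**
Reactants: 9 4βH,5βH-eudesm-8-en-3-one
Product: 10 3-(trifluoromethanesulfonyloxy)-5βH-eudesma-3,8-diene
Conditions: Tf2O, 2,6-di-tert-butyl-4-methylpyridine, CH2Cl2, 0 °C to rt
Reagents that add atoms: trifluoromethanesulfonic anhydride, O=S(=O)(OS(=O)(=O)C(F)(F)F)C(F)(F)F
Why: Thermodynamic enol triflate formation with triflic anhydride and a hindered pyridine base should give the more substituted C3=C4 isomer, favoured both by the C4 methyl and by the general tendency of cis-fused 3-ketones to enolise toward C4, while the isolated C8=C9 alkene does not react.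

**Step 7**
Reactants: 10 3-(trifluoromethanesulfonyloxy)-5βH-eudesma-3,8-diene
Product: 12 8α-hydroxy-3-(trifluoromethanesulfonyloxy)-5βH-eudesm-3-ene, via C8 alkylborane 11 (not isolated)
Conditions: BH3·THF, THF, 0 °C to rt; then NaBO3·4H2O, H2O, rt
Reagents that add atoms: sodium perborate tetrahydrate (NaBO3·4H2O), O[B-]1(O)OO[B-](O)(O)OO1.[Na+].[Na+]
Why: In this hydroboration–oxidation borane should add syn to the only reactive alkene (the tetrasubstituted, electron-poor enol triflate is inert), placing boron on C8, the carbon remote from the quaternary C10, from the α face anti to the C10 methyl and the C7 isopropyl, and perborate should oxidise the C–B bond with retention at a pH that spares the triflate.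

**Step 8**
Reactants: 12 8α-hydroxy-3-(trifluoromethanesulfonyloxy)-5βH-eudesm-3-ene
Product: 13 3-(trifluoromethanesulfonyloxy)-5βH-eudesm-3-en-8-one
Conditions: Dess–Martin periodinane, CH2Cl2, rt
Reagents that add atoms: none
Why: Dess–Martin oxidation of the secondary alcohol under near-neutral conditions should give the C8 ketone without epimerising the adjacent C7 centre or touching the enol triflate, which completes the 1,2-carbonyl transposition.

**Step 9**
Reactants: 13 3-(trifluoromethanesulfonyloxy)-5βH-eudesm-3-en-8-one
Product: 14 5βH-eudesm-3-en-8-one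
Conditions: Pd(OAc)2 (cat.), PPh3, Bu3N, HCO2H, DMF, 60 °C
Reagents that add atoms: none
Why: The same palladium-catalysed formate reduction of an enol triflate should now release the trisubstituted C3=C4 alkene, a saturated ketone being inert to it, and any erosion at C7 under the amine buffer would be corrected in step 11.

**Step 10**
Reactants: 14 5βH-eudesm-3-en-8-one
Product: 17 4α-acetoxy-3α-hydroxy-5βH-eudesman-8-one, via iodoacetate 15 (not isolated), via acetoxonium acetate 16 (not isolated)
Conditions: I2, AgOAc, AcOH, rt; then H2O/AcOH, 90 °C
Reagents that add atoms: silver acetate, CC(=O)[O-].[Ag+]; water, O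
Why: In the Woodward cis-hydroxylation the iodonium ion should form on the open convex β face of ring A (the α face is covered by ring B, whose C9 is axial on ring A), acetate opens it anti at the tertiary C4, silver-assisted loss of iodide with participation of that acetate gives the cis-fused acetoxonium ion on the α face, and water opens this ion to the cis-3α,4α-diol monoacetate, drawn as the axial C4 acetate although its 3-acetate isomer would serve equally in step 11.

**Step 11**
Reactants: 17 4α-acetoxy-3α-hydroxy-5βH-eudesman-8-one
Product: 18 3α,4α-dihydroxy-5βH-eudesman-8-one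
Conditions: K2CO3 (cat.), MeOH, rt
Reagents that add atoms: none
Why: Base-catalysed methanolysis (transesterification) should remove the acetate from whichever oxygen carries it to give a single diol, and the same mild base would return any C7 epimer to the 7β form, which is strongly favoured here because the isopropyl is equatorial only in the conformer that avoids a syn-diaxial C4-methyl/C10-methyl contact.

**Step 12**
Reactants: 18 3α,4α-dihydroxy-5βH-eudesman-8-one
Product: 19 3α-angeloyloxy-4α-hydroxy-5βH-eudesman-8-one
Conditions: angelic acid, 2,4,6-trichlorobenzoyl chloride, Et3N, toluene, rt; then 18, 80 °C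
Reagents that add atoms: angelic acid, C/C=C(/C)C(=O)O
Why: Yamaguchi-type esterification through the preformed mixed anhydride should acylate only the equatorial secondary C3 hydroxyl (the axial tertiary C4 hydroxyl does not react), and omitting DMAP avoids the addition–elimination pathway that isomerises angelates to tiglates, so the Z double bond is kept.

**Step 13**
Reactants: 19 3α-angeloyloxy-4α-hydroxy-5βH-eudesman-8-one
Product: 20 4α-acetoxy-3α-angeloyloxy-5βH-eudesman-8-one (target)
Conditions: Ac2O, TMSOTf (cat.), CH2Cl2, −40 to 0 °C
Reagents that add atoms: acetic anhydride, CC(=O)OC(C)=O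
Why: Silyl-triflate-catalysed acetylation with acetic anhydride generates a strongly electrophilic acylating species that should esterify the hindered tertiary alcohol quickly at low temperature, and the base-free medium disfavours migration of the neighbouring angeloyl group and enolisation at C7.

**Compound list**
1 | (S)-(+)-carvone | CC1=CC[C@H](C(C)=C)CC1=O | starting material
2 | (S)-carvotanacetone, (S)-5-isopropyl-2-methylcyclohex-2-en-1-one | CC1=CC[C@H](C(C)C)CC1=O | intermediate
3 | pent-1-en-3-one | CCC(=O)C=C | starting material
4 | (Z)-3-(tert-butyldimethylsilyloxy)penta-1,3-diene | C=C/C(O[Si](C)(C)C(C)(C)C)=C/C | intermediate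
5 | 3-(tert-butyldimethylsilyloxy)-4βH,5βH-eudesm-2-en-9-one (cis-fused adduct; 4α-Me, 10β-Me, 7β-iPr) | CC(C)(C)[Si](C)(C)OC1=CC[C@]2(C)C(=O)C[C@@H](C(C)C)C[C@@H]2[C@@H]1C | intermediate
6 | potassium C8=C9 enolate of 5 (not isolated) | CC(C)(C)[Si](C)(C)OC1=CC[C@]2(C)C([O-])=C[C@@H](C(C)C)C[C@@H]2[C@@H]1C.[K+] | intermediate
7 | 3-(tert-butyldimethylsilyloxy)-9-(trifluoromethanesulfonyloxy)-4βH,5βH-eudesma-2,8-diene | CC(C)(C)[Si](C)(C)OC1=CC[C@]2(C)C(OS(=O)(=O)C(F)(F)F)=C[C@@H](C(C)C)C[C@@H]2[C@@H]1C | intermediate
8 | 3-(tert-butyldimethylsilyloxy)-4βH,5βH-eudesma-2,8-diene (not isolated) | CC(C)(C)[Si](C)(C)OC1=CC[C@]2(C)C=C[C@@H](C(C)C)C[C@@H]2[C@@H]1C | intermediate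
9 | 4βH,5βH-eudesm-8-en-3-one | O=C1CC[C@]2(C)C=C[C@@H](C(C)C)C[C@@H]2[C@@H]1C | intermediate
10 | 3-(trifluoromethanesulfonyloxy)-5βH-eudesma-3,8-diene | FC(F)(F)S(=O)(=O)OC=1CC[C@]2(C)C=C[C@@H](C(C)C)C[C@@H]2C=1C | intermediate
11 | 8α-boranyl-3-(trifluoromethanesulfonyloxy)-5βH-eudesm-3-ene (monoalkylborane; not isolated) | FC(F)(F)S(=O)(=O)OC=1CC[C@]2(C)C[C@H](B)[C@@H](C(C)C)C[C@@H]2C=1C | intermediate
12 | 8α-hydroxy-3-(trifluoromethanesulfonyloxy)-5βH-eudesm-3-ene | FC(F)(F)S(=O)(=O)OC=1CC[C@]2(C)C[C@H](O)[C@@H](C(C)C)C[C@@H]2C=1C | intermediate
13 | 3-(trifluoromethanesulfonyloxy)-5βH-eudesm-3-en-8-one | FC(F)(F)S(=O)(=O)OC=1CC[C@]2(C)CC(=O)[C@@H](C(C)C)C[C@@H]2C=1C | intermediate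
14 | 5βH-eudesm-3-en-8-one | C=1CC[C@]2(C)CC(=O)[C@@H](C(C)C)C[C@@H]2C=1C | intermediate
15 | 4α-acetoxy-3β-iodo-5βH-eudesman-8-one (not isolated) | I[C@H]1CC[C@]2(C)CC(=O)[C@@H](C(C)C)C[C@@H]2[C@]1(C)OC(C)=O | intermediate
16 | α-face 3,4-acetoxonium ion (2-methyl-1,3-dioxolan-2-ylium) of 5βH-eudesman-8-one, acetate salt (not isolated) | O3[C@@H]1CC[C@]2(C)CC(=O)[C@@H](C(C)C)C[C@@H]2[C@]1(C)[O+]=C3C.CC(=O)[O-] | intermediate
17 | 4α-acetoxy-3α-hydroxy-5βH-eudesman-8-one | O[C@@H]1CC[C@]2(C)CC(=O)[C@@H](C(C)C)C[C@@H]2[C@]1(C)OC(C)=O | intermediate
18 | 3α,4α-dihydroxy-5βH-eudesman-8-one | O[C@@H]1CC[C@]2(C)CC(=O)[C@@H](C(C)C)C[C@@H]2[C@]1(C)O | intermediate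
19 | 3α-angeloyloxy-4α-hydroxy-5βH-eudesman-8-one | C/C=C(/C)C(=O)O[C@@H]1CC[C@]2(C)CC(=O)[C@@H](C(C)C)C[C@@H]2[C@]1(C)O | intermediate
20 | 4α-acetoxy-3α-angeloyloxy-5βH-eudesman-8-one (CNP0322180.1) | C/C=C(/C)C(=O)O[C@@H]1CC[C@]2(C)CC(=O)[C@@H](C(C)C)C[C@@H]2[C@]1(C)OC(C)=O | target

**Step count**
Total: 13 steps. Longest linear sequence: 12 steps (1 to 20 through steps 1 and 3–13); diene 4 is made in one step (step 2).

**Steps most likely to fail**

Step 7 (hydroboration–oxidation). Borane may add to C9 as well as C8, the hindered ring B alkene may react slowly, or the enol triflate may be cleaved during the oxidative work-up. The fallback puts oxygen on both carbons and then removes it from C9. Setting out from 10, OsO4 (cat.) with NMO in acetone/H2O should dihydroxylate only the C8=C9 alkene, from the α face away from the C10 methyl, to give 3-(trifluoromethanesulfonyloxy)-5βH-eudesm-3-ene-8α,9α-diol F1. The C9 hydroxyl is neopentyl, so TEMPO/PhI(OAc)2 should oxidise only the less hindered C8 carbinol and give 9α-hydroxy-3-(trifluoromethanesulfonyloxy)-5βH-eudesm-3-en-8-one F2. SmI2 in THF/MeOH at −78 °C should then cleave the C–O bond next to the ketone, and the sequence returns to the route at 13.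

Step 10 (Woodward cis-hydroxylation). The iodonium ion may form on the α face instead of the β face, which would end in the 3β,4β-diol, or iodination next to the C8 ketone may compete. The fallback is a concerted osmylation, which delivers both oxygens to the face the reagent attacks and is therefore stereochemically complementary to the Woodward sequence. Setting out from 14, OsO4 (cat.) with NMO in acetone/H2O would give diol 18 directly if the α face proves to be the open one, and the route is rejoined at 18; this detour makes no compound outside the list (F0).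

Step 13 (tertiary acetylation). Acylation of the axial tertiary hydroxyl may be slow, and the acidic activator may cause ionisation or elimination at C4, migration of the angeloyl group, or Z-to-E isomerisation of the angelate. The fallback never acylates the tertiary alcohol directly. Setting out from 18, trimethyl orthoacetate with PPTS in CH2Cl2 should give the cyclic 3α,4α-orthoacetate (2-methoxy-2-methyl-1,3-dioxolane) of 5βH-eudesman-8-one F3. Mild aqueous acetic acid should open it under stereoelectronic control to the axial ester, that is the tertiary C4 acetate 17. Angeloylation of the free C3 hydroxyl of 17 under the conditions of step 12 then gives the target, so this path rejoins the route at 20.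

**Further compounds**
F1 | step 7 | 3-(trifluoromethanesulfonyloxy)-5βH-eudesm-3-ene-8α,9α-diol | FC(F)(F)S(=O)(=O)OC=1CC[C@]2(C)[C@H](O)[C@H](O)[C@@H](C(C)C)C[C@@H]2C=1C
F2 | step 7 | 9α-hydroxy-3-(trifluoromethanesulfonyloxy)-5βH-eudesm-3-en-8-one | FC(F)(F)S(=O)(=O)OC=1CC[C@]2(C)[C@H](O)C(=O)[C@@H](C(C)C)C[C@@H]2C=1C
F0 | step 10 | none | none
F3 | step 13 | cyclic 3α,4α-orthoacetate (2-methoxy-2-methyl-1,3-dioxolane) of 5βH-eudesman-8-one | COC3(C)O[C@@H]1CC[C@]2(C)CC(=O)[C@@H](C(C)C)C[C@@H]2[C@]1(C)O3
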